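Two questions stand here, and both ask how the rate of making target answers a change in one charge.

| flask | starting material | coupling partner | free catalyst | remark |
|---|---|---|---|---|
| south-east | 0.47 M | 0.95 equiv | 5 mol% | the very flask that is asked about, followed so far |
| flask | 0.47 M | 0.950 equiv | 5 mol% |  |

- apparent order in free catalyst when 20% of the starting material are converted (percent change of the rate of making target for one percent more free catalyst charged)
- apparent order in coupling partner when 20% of the starting material are converted (percent change of the rate of making target for one percent more coupling partner charged)

- what was read earlier has a scatter of 1.5 percentage points, one standard deviation
- no earlier run changes the charge of free catalyst; that part of a forecast is a guess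
- no earlier run changes the charge of coupling partner; that part of a forecast is a guess

- south-east (time / h: target / %, starting material / %): 3.00: 24, 39; 6.00: 41, 16; 10.0: 53, 6; 15.0: 59, 2; 25.0: 59, 3; 40.0: 59, 0

(scatter of a reading: 1.5 percentage points)

I read this table column against column. In its first row the starting material has lost 61.0% and the target stands at 24%, so the selectivity s, target made per starting material lost, reads 0.393. What is neither target nor starting material reads 37.0% in that row and 41.0% in the last, so that gap is open early.

The starting-material column I integrate as a first-order decay, exp(−kt), which gives k = 0.314 h⁻¹ from the first row. By this decay a conversion of 20% falls at 0.711 h; I carry s over from the first row to that moment, as an assumption, and s, k and the starting material still present give an estimated rate of making target of 0.0464 M h⁻¹.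

Dividing the catalyst charged by this rate gives τ = 0.506 h, my turn time: the time one catalyst takes per target made, the inverse of the turnover frequency. For a catalyst passing through steps in a row, at a fixed conversion, I take a reagent's order to follow the share of τ spent in the step that uses it. The rate is the catalyst charged over τ, so if τ stays as it is I commit to an order near 1 in free catalyst, but one charge of coupling partner gives me no share.

The forecast says 1 in free catalyst and 0.7 in coupling partner, holding that “Partner probably enters downstream”.

The flask gives 0.92 in free catalyst and 0.48 in coupling partner. Its rate of making target at 20% conversion is 1.12 M d⁻¹, reached after 0.600 h, earlier than my time.

    coupling partner + free catalyst → catalyst intermediate A (k = 0.210 M⁻¹ min⁻¹)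
    starting material + catalyst intermediate A → catalyst intermediate B (k = 1.20 M⁻¹ min⁻¹)
    catalyst intermediate B → by-product + catalyst intermediate C (k = 0.0780 min⁻¹)
    catalyst intermediate C ⇌ free catalyst + target (K = 0.160 M, k = 1.20 min⁻¹)
    2 starting material → self-condensation product (k = 0.00460 M⁻¹ min⁻¹)

With partner as charged, the step of coupling partner with free catalyst takes 0.178 h per turn, a third of my τ, and the order in coupling partner stands higher, at 0.48.

(The readings are calculated on assumed constants; scatter was added.)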